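(The data are calculated from invented constants, noise included.)

| flask | starting material | coupling partner | protic impurity | remark | time |
|---|---|---|---|---|---|
| cedar | 0.11 M | 0.10 M | 0.11 M | run made earlier |  |
| oak | 0.11 M | 0.40 M | 0.11 M | run made earlier |  |
| blue | 0.11 M | 0.120 M | 0.110 M |  | 20 min |
| violet | 0.11 M | 0.250 M | 0.110 M |  | 20 min |
| ochre | 0.11 M | 0.500 M | 0.110 M |  | 20 min |

- cedar (time / min: target / %): 1.50: 2.0; 2.50: 3.6; 4.00: 4.5; 8.00: 5.5; 12.0: 6.9; 20.0: 7.5
- oak (time / min: target / %): 1.50: 6.8; 2.50: 9.6; 4.00: 12.0; 8.00: 13.5; 12.0: 13.2; 20.0: 9.9

(readings scatter by 0.3 percentage points)

- percent here means starting material units held: one self-condensation product counts as two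
- the earlier runs were read with a standard deviation of 0.3 percentage points
- steps thought possible: starting material + coupling partner -> target; starting material + 2 coupling partner -> side product; 2 starting material -> self-condensation product; starting material + protic impurity -> quenched substrate; coupling partner + target -> over-reaction product
- "hardly changes" means that all values lie within two and a half points (for a concentration: within two and a half percent of the largest)

* amount of target at the end, in percent of the starting material charged for blue, violet, ochre, in this order
* the shape of the row from first to last (hardly changes / falls all the way / rises all the way / falls, then rises / rises, then falls)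

The easy step comes first: between 12.0 min and 20.0 min the oak run's target falls from 13.2% to 9.9%, and since oak's coupling partner stands in excess, I treat this fall as a pseudo-first-order loss and divide by the charge, which gives 0.0899 M⁻¹ min⁻¹. I call this the loss constant, the fraction of target lost per minute for each mole per litre of coupling partner charged.

Now I solve the flask at both ends. In one version the target is made at the last moment and none is lost, so the amount made equals the amount read; in the other it is made at the first moment and lives through the whole run, so the reading must be divided by the exponential of minus loss constant, charge and time. I take the real flask to lie between, which puts my estimate of the amount made between 7.5% and 8.98% in cedar, and between 9.9% and 20.3% in oak.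

I commit to the harsher end. Joining its two amounts by a power of the charge gives the exponent 0.589, and ochre's charge is larger than oak's, so its value is an extrapolation. Multiplying by survival gives 8.06%, 9.83% and 9.43%, with a top near 0.328 M. That span of 1.8 percentage points lies inside the margin, so I say the row hardly changes.

The forecast gives 8.6%, 11% and 7.8%, shaped rises, then falls, and its loss constant differs from mine: “Oak's decline from 12 to 20 min gives over-reaction k ≈ 0.13 /M/min, with some formation still continuing.”

The flask gives 8.61%, 11.4% and 8.50%, shaped rises, then falls, with a span of 2.9 points, which is outside the margin, so the forecast's shape stands and mine does not.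

    starting material + coupling partner → target (k = 0.00300 M⁻¹ s⁻¹)
    starting material + 2 coupling partner → side product (k = 0.0150 M⁻² s⁻¹)
    2 starting material → self-condensation product (k = 0.0130 M⁻¹ s⁻¹)
    starting material + protic impurity → quenched substrate (k = 0.0130 M⁻¹ s⁻¹)
    coupling partner + target → over-reaction product (k = 0.00210 M⁻¹ s⁻¹)

Ochre ends with 42.6% of side product against 5.55% in blue. The loss constant takes ochre's target of 12.8% at 10.0 min to 8.14% at 20.0 min, where the flask holds 8.50%. On violet it takes 11.4% at 20.0 min to 0.200% at 200 min, where the flask holds 0.242%.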